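## Analysis of the target

The target 16 is a diaryl ketone in which ring A is a 2-hydroxy-4,6-dimethoxyphenyl group and the other aryl carbon is C5 of a 7-hydroxy-2,2-dimethyl-2H-chromene (benzene ring B fused to pyran ring C). There is no stereocentre: C2 carries two methyl groups and the C3=C4 double bond lies in a six-membered ring, so only constitution has to be controlled. The sensitive groups are the electron-rich C3=C4 bond (acid, electrophiles, hydrogenation), two free phenols, and a ketone crowded by O2'/O6' on ring A and by C4a with its peri C4–H on ring B. The main difficulty is positional: on ring B the aroyl group at C5 is meta to both O7 and O1, so no electrophilic acylation of a 7-oxygenated chromene can place it there, and on ring A the carbonyl must sit between a hydroxyl and a methoxyl, not between the two methoxyls. The strategy rests on one feature: with oxygen at C5 in place of the carbonyl carbon, ring B has the symmetric 1,3,5-trioxygenated pattern (O1, O5, O7), so ring C can be fused without a regiochemical choice and the C5–O bond can then be exchanged for C5–C(=O). What remains to be controlled is O5 against O7 on ring B and the site of metalation on ring A.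

## Retrosynthetic reasoning

**16 ⇐ 15 ⇐ 14.** The last two operations cut only the O–Si and O–C bonds of protecting groups. O7 is carried as a triisopropylsilyl ether because it must survive sulfonylation, hydride, an acid-catalysed dehydration and a hot, chloride-rich carbonylation, and then leave under fluoride alone. O2' is carried as a methoxymethyl ether because that group also directs the metalation of ring A and is removed by dilute acid. The silyl ether is removed first so that the final step is a simple acid treatment.

**14 ⇐ 8 + 12 + 13.** Both bonds to the carbonyl carbon, C5–C(=O) and C(=O)–C1', are cut together, leaving the chromenyl triflate 8, the arylstannane 12 and carbon monoxide 13. Cutting here turns the awkward C5 carbon substituent into a C5–O bond, so ring B becomes a phloroglucinol derivative. It also fixes the ring A position through the tin-bearing carbon, where an acylation of ring A would give ortho/para mixtures. The forward reaction must make CO insertion precede a slow transmetalation from a di-ortho-substituted stannane. A chelating ferrocenyl diphosphine on palladium, chloride, a copper co-catalyst and moderate CO pressure are chosen for that reason.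

**8 ⇐ 7 ⇐ 6.** The C3=C4 double bond is traced back to a C4 ketone through the carbinol 7. This costs two steps, but it keeps the acid-sensitive alkene out of the early steps. It also supplies the C4 carbonyl that the next disconnection needs.

**6 ⇐ 5 ⇐ 4.** The C5–O sulfonate bond and the O7–Si bond are cut in turn, back to the diol 4. In 4 the O5–H is held in a hydrogen bond to the C4 carbonyl and flanked by C4a, while O7–H is free and more acidic, so silylation should go to O7 and leave O5 for the triflate. A shorter plan was weighed and not adopted: closing ring C on 1 directly as a chromene with an α,β-unsaturated aldehyde, then relying on the steric difference between O5 and O7 to steer a bulky silyl group. An ortho alkenyl group with a peri hydrogen is a weak discriminator between two phenols. That condensation is also prone to a second and third annulation on the still-activated ring.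

**4 ⇐ 1 + 2 (through 3).** Ring C is opened at C4–C4a and O1–C2, giving phloroglucinol 1 and the unsaturated acid 2. All three ring positions of 1 are equivalent, so the acylation can give only 3. The ketone of 3 then deactivates the ring, so annulation stops after one ring.

**12 ⇐ 11 ⇐ 10 ⇐ 9.** The C–Sn bond is cut back to the aryllithium 11, which comes from the methoxymethyl ether 10 by directed ortho-metalation, and 10 from the phenol 9. The acetal is the stronger directing group, and there are two equivalent positions next to it against one between the methoxyls. Both factors favour the wanted carbon.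

## Alternatives that were turned down

**Alternative 1:** *Disconnection:* ring C is opened at C3–C4 and O1–C2. This leaves the salicylaldehyde methyl 5-[(tert-butyldimethylsilyl)oxy]-2-formyl-3-hydroxybenzoate A2, whose ester carbon is the future ketone carbon, and (2-methylprop-1-en-1-yl)boronic acid A3.
- *Forward key step:* A2 condenses with dibenzylamine A4 to an iminium ion, and the boronate formed from A3 on the phenoxide delivers the alkenyl group to the iminium carbon (Petasis borono-Mannich). Heating expels A4 to a vinyl ortho-quinone methide, and oxa-6π electrocyclisation gives methyl 7-[(tert-butyldimethylsilyl)oxy]-2,2-dimethyl-2H-chromene-5-carboxylate A1.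
- *For it:* the aldehyde of A2 dictates where ring C is fused, the C5 carbon is present from the start, and neither tin nor 13 is needed. The later union would be addition of aryllithium 11 to a C5 aldehyde followed by oxidation. That is the most dependable way to a crowded benzophenone, so on the reliability of the carbonyl-forming event this plan is stronger.
- *Against it:* A2 is a 1,2,3,5-tetrasubstituted arene. It would have to come from methyl 3,5-dihydroxybenzoate A5 by monosilylation of a symmetric diol and formylation at the crowded carbon between ester and hydroxyl, in competition with the carbon of A5 that lies between the two oxygens. The regiochemical problem is moved, not removed. A1 also needs reduction to the aldehyde, addition and re-oxidation before deprotection.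
- *Comparison:* the longest line is estimated at three to four steps more. The chosen route offers a symmetric start, hydrogen-bond-controlled differentiation and a one-step union, at the price of a more demanding coupling.

**Alternative 2:** *Disconnection:* the C5–C(=O) and C4a–C4 bonds of ring B are cut in one operation. Ring B becomes 1-iodo-2,4-bis(methoxymethoxy)benzene A7, ring A becomes 2,4-dimethoxy-6-(methoxymethoxy)benzoic anhydride A8, and C2–C4 of ring C becomes 2-methylbut-3-en-2-ol A9.
- *Forward key step:* palladium adds to the C–I bond of A7, norbornene A10 inserts, and a palladacycle forms at the free ortho carbon. A8 acylates that carbon through a tetravalent palladium intermediate and A10 is extruded. The arylpalladium species at the former C–I carbon then ends in a Heck reaction with A9, giving [2-[(E)-3-hydroxy-3-methylbut-1-enyl]-3,5-bis(methoxymethoxy)phenyl][2,4-dimethoxy-6-(methoxymethoxy)phenyl]methanone A6. Acid would then remove the three acetals and close ring C from the allylic alcohol.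
- *For it:* this is the most convergent plan. Two carbon substituents of ring B arrive in one flask and their positions are fixed by the iodide of A7, so neither an O5/O7 question nor a metalation question arises. On step economy it is stronger than the chosen route.
- *Against it:* ortho-acylation in this manifold is established for unhindered aroyl donors. A8 is di-ortho-substituted and electron-rich, so its addition to an already crowded palladacycle is where failure is expected, and half of the ring A material leaves as carboxylate. A6 has an E alkene, so ring closure must pass through an allylic cation on a ring that carries a deactivating ketone and free phenols. A8 itself costs a carboxylation of 11 and a dehydration.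
- *Comparison:* the ceiling is higher, but precedent at the decisive bond is much thinner. The chosen strategy confines its uncertainty to one elementary step of a well-understood catalytic cycle and has a bypass by known chemistry from the same triflate 8.

**Alternative 3:** *Disconnection:* ring C is cut at C4a–C4, C8a–O1 and O1–C2, leaving an aryne and an enal. The aryne precursor is 2-bromo-4-(methoxymethoxy)-6-(trimethylsilyl)phenyl trifluoromethanesulfonate A12.
- *Forward key step:* fluoride releases 3-bromo-5-(methoxymethoxy)benzyne A13 from A12. The carbonyl oxygen of 3-methylbut-2-enal A14 attacks the carbon of A13 remote from bromine, and the resulting aryl anion next to bromine closes onto the carbonyl carbon. The benzoxete opens to a vinyl ortho-quinone methide, and oxa-6π closure gives 5-bromo-7-(methoxymethoxy)-2,2-dimethyl-2H-chromene A11.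
- *For it:* ring C is placed regiospecifically by the inductive effect of bromine in A13, O7 is differentiated from the outset, and the C5 bromide of A11 is a sturdier handle than a triflate. On regiocontrol of ring B this plan is at least as strong as the chosen one.
- *Against it:* A12 is a 1,2,3,5-tetrasubstituted arene that needs about four to five steps. The [2+2] reaction of A13 with the carbonyl group of A14 competes with a second aryne addition to the quinone methide and with ene pathways. A11 still lacks the ketone, so a further union at C5 is needed, either bromine–lithium exchange and addition to a ring A aldehyde with re-oxidation, or the same carbonylation with 12 and 13.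
- *Comparison:* the plan spends its key step on ring C, which the chosen route makes by routine chemistry, and leaves the hard bond for later. The chosen route uses its key step on the hard bond and reaches the precursor in five reliable steps from 1.

Key step: step 8

Remark on the chemistry: the target is achiral; the only stereocentre on the way (C4 of 7) is formed as a racemate and is removed in step 5.

## Route

Step 1
Reactants: 1 phloroglucinol (anhydrous); 2 3-methylbut-2-enoic acid
Product: 4 5,7-dihydroxy-2,2-dimethylchroman-4-one, via 3-methyl-1-(2,4,6-trihydroxyphenyl)but-2-en-1-one 3 (not isolated)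
Conditions: MeSO3H, P2O5, 70 °C
Reagents that add atoms: none
Why: Friedel–Crafts acylation of the symmetric triol by the activated acid gives the aryl enone 3, whose ortho hydroxyl closes ring C by intramolecular oxa-Michael addition; all ring positions of 1 are equivalent and the new ketone deactivates the ring, so one chromanone should form.

Step 2
Reactants: 4 5,7-dihydroxy-2,2-dimethylchroman-4-one
Product: 5 5-hydroxy-2,2-dimethyl-7-(triisopropylsilyloxy)chroman-4-one
Conditions: TIPSCl (1.05 equiv), imidazole, DMF, 0 °C
Reagents that add atoms: triisopropylsilyl chloride (TIPSCl), CC(C)[Si](Cl)(C(C)C)C(C)C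
Why: Selective phenol silylation: O5–H is tied up in a six-membered hydrogen bond to the C4 carbonyl and flanked by C4a, while O7–H is unhindered and the more acidic (para to the carbonyl), so the bulky silyl chloride should take O7 only.

Step 3
Reactants: 5 5-hydroxy-2,2-dimethyl-7-(triisopropylsilyloxy)chroman-4-one
Product: 6 2,2-dimethyl-4-oxo-7-(triisopropylsilyloxy)chroman-5-yl trifluoromethanesulfonate
Conditions: Tf2O, pyridine, CH2Cl2, 0 °C → rt
Reagents that add atoms: trifluoromethanesulfonic anhydride (Tf2O), O=S(=O)(OS(=O)(=O)C(F)(F)F)C(F)(F)F
Why: O-Sulfonylation of the remaining phenol by the N-triflylpyridinium species; hydrogen-bonded ortho-acyl phenols are triflated routinely this way and the aryl silyl ether is inert.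

Step 4
Reactants: 6 2,2-dimethyl-4-oxo-7-(triisopropylsilyloxy)chroman-5-yl trifluoromethanesulfonate
Product: 7 4-hydroxy-2,2-dimethyl-7-(triisopropylsilyloxy)chroman-5-yl trifluoromethanesulfonate (racemate)
Conditions: NaBH4, THF/MeOH, 0 °C
Reagents that add atoms: none
Why: Borohydride reduction of an aryl ketone that is now activated by the ortho sulfonate, not deactivated by a phenoxide; the C4 carbinol forms as a racemate, which is of no consequence because C4 becomes sp2 in the next step.

Step 5
Reactants: 7 4-hydroxy-2,2-dimethyl-7-(triisopropylsilyloxy)chroman-5-yl trifluoromethanesulfonate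
Product: 8 2,2-dimethyl-7-(triisopropylsilyloxy)-2H-chromen-5-yl trifluoromethanesulfonate
Conditions: TsOH·H2O (cat.), toluene, 80 °C
Reagents that add atoms: none
Why: Acid-catalysed E1 dehydration of a chroman-4-ol; the C4 cation is stabilised by O1 (ortho) and O7 (para) and loses a C3 proton to give the conjugated 2H-chromene, with the aryl triflate and the aryl silyl ether unaffected.

Step 6
Reactants: 9 3,5-dimethoxyphenol
Product: 10 1,3-dimethoxy-5-(methoxymethoxy)benzene
Conditions: MOMCl, i-Pr2NEt, CH2Cl2, 0 °C → rt
Reagents that add atoms: chloromethyl methyl ether (MOMCl), COCCl
Why: O-Alkylation of the phenol with the reactive α-chloro ether (methoxymethyl protection).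

Step 7
Reactants: 10 1,3-dimethoxy-5-(methoxymethoxy)benzene
Product: 12 tributyl[2,4-dimethoxy-6-(methoxymethoxy)phenyl]stannane, via 2,4-dimethoxy-6-(methoxymethoxy)phenyllithium 11 (not isolated)
Conditions: n-BuLi, THF, 0 °C; then Bu3SnCl, −78 °C → rt
Reagents that add atoms: tributyltin chloride (Bu3SnCl), CCCC[Sn](Cl)(CCCC)CCCC
Why: Directed ortho-metalation: the acetal chelates lithium and is a stronger director than methoxyl, and two equivalent carbons lie between it and a methoxyl against one between the methoxyls, so lithiation should give 11, which is trapped at tin.

Step 8
Reactants: 8 2,2-dimethyl-7-(triisopropylsilyloxy)-2H-chromen-5-yl trifluoromethanesulfonate; 12 tributyl[2,4-dimethoxy-6-(methoxymethoxy)phenyl]stannane; 13 carbon monoxide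
Product: 14 [2,4-dimethoxy-6-(methoxymethoxy)phenyl][2,2-dimethyl-7-(triisopropylsilyloxy)-2H-chromen-5-yl]methanone
Conditions: PdCl2(dppf) (10 mol%; dppf = Fe(C5H4PPh2)2), LiCl (3 equiv), CuI (10 mol%), CO (3 bar), 4 Å MS, DMF, 80 °C
Reagents that add atoms: none
Why: Carbonylative Stille coupling, the known three-component reaction of aryl triflates, CO and arylstannanes. The divalent palladium precatalyst is reduced in the flask to zerovalent palladium, which adds into the C5–O bond of 8, and chloride from LiCl turns the cationic arylpalladium triflate into a neutral, longer-lived chloride complex. Coordination and migratory insertion of 13 give the aroyl divalent palladium complex and so form the C5–C(=O) bond. The aryl group of 12 is passed to palladium by way of an arylcopper species formed with CuI (monovalent copper), and reductive elimination forms the C(=O)–C1' bond and returns zerovalent palladium. No ring is closed and no stereocentre is formed. The selectivity needed is ketone over direct biaryl; the substrate secures it, because the tin-bearing carbon of 12 is flanked by two alkoxy groups and transmetalates slowly, so CO insertion under pressure comes first and the acylpalladium species is the better acceptor for the aryl group. The wide bite angle of dppf should speed reductive elimination of the crowded ketone. The triflate is the only C–O bond able to add to palladium, and the silyl ether, the acetal and the cis-disubstituted ring alkene are spectators.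

Step 9
Reactants: 14 [2,4-dimethoxy-6-(methoxymethoxy)phenyl][2,2-dimethyl-7-(triisopropylsilyloxy)-2H-chromen-5-yl]methanone
Product: 15 [2,4-dimethoxy-6-(methoxymethoxy)phenyl](7-hydroxy-2,2-dimethyl-2H-chromen-5-yl)methanone
Conditions: TBAF, THF, 0 °C; aq. NH4Cl
Reagents that add atoms: none
Why: Fluoride-induced cleavage of the aryl silyl ether, driven by the Si–F bond and the good phenoxide leaving group; the acetal, the ketone and the chromene are inert to fluoride.

Step 10
Reactants: 15 [2,4-dimethoxy-6-(methoxymethoxy)phenyl](7-hydroxy-2,2-dimethyl-2H-chromen-5-yl)methanone
Product: 16 (2-hydroxy-4,6-dimethoxyphenyl)(7-hydroxy-2,2-dimethyl-2H-chromen-5-yl)methanone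
Conditions: HCl (cat.), MeOH, 40 °C
Reagents that add atoms: none
Why: Acid-catalysed methanolysis of the aryl methoxymethyl acetal; the freed phenol is stabilised by a hydrogen bond to the ketone, and a chromene carrying an electron-withdrawing aroyl group at C5 should tolerate dilute methanolic acid.

## Compound list

1 | phloroglucinol (benzene-1,3,5-triol) | Oc1cc(O)cc(O)c1 | starting material
2 | 3-methylbut-2-enoic acid | CC(C)=CC(=O)O | starting material
3 | 3-methyl-1-(2,4,6-trihydroxyphenyl)but-2-en-1-one | CC(C)=CC(=O)c1c(O)cc(O)cc1O | intermediate
4 | 5,7-dihydroxy-2,2-dimethylchroman-4-one | CC1(C)CC(=O)c2c(O)cc(O)cc2O1 | intermediate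
5 | 5-hydroxy-2,2-dimethyl-7-(triisopropylsilyloxy)chroman-4-one | CC(C)[Si](Oc1cc(O)c2C(=O)CC(C)(C)Oc2c1)(C(C)C)C(C)C | intermediate
6 | 2,2-dimethyl-4-oxo-7-(triisopropylsilyloxy)chroman-5-yl trifluoromethanesulfonate | CC(C)[Si](Oc1cc(OS(=O)(=O)C(F)(F)F)c2C(=O)CC(C)(C)Oc2c1)(C(C)C)C(C)C | intermediate
7 | 4-hydroxy-2,2-dimethyl-7-(triisopropylsilyloxy)chroman-5-yl trifluoromethanesulfonate (racemate) | CC(C)[Si](Oc1cc(OS(=O)(=O)C(F)(F)F)c2C(O)CC(C)(C)Oc2c1)(C(C)C)C(C)C | intermediate
8 | 2,2-dimethyl-7-(triisopropylsilyloxy)-2H-chromen-5-yl trifluoromethanesulfonate | CC1(C)C=Cc2c(OS(=O)(=O)C(F)(F)F)cc(O[Si](C(C)C)(C(C)C)C(C)C)cc2O1 | intermediate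
9 | 3,5-dimethoxyphenol | COc1cc(O)cc(OC)c1 | starting material
10 | 1,3-dimethoxy-5-(methoxymethoxy)benzene | COCOc1cc(OC)cc(OC)c1 | intermediate
11 | 2,4-dimethoxy-6-(methoxymethoxy)phenyllithium | [Li]c1c(OCOC)cc(OC)cc1OC | intermediate
12 | tributyl[2,4-dimethoxy-6-(methoxymethoxy)phenyl]stannane | CCCC[Sn](CCCC)(CCCC)c1c(OCOC)cc(OC)cc1OC | intermediate
13 | carbon monoxide | [C-]#[O+] | starting material
14 | [2,4-dimethoxy-6-(methoxymethoxy)phenyl][2,2-dimethyl-7-(triisopropylsilyloxy)-2H-chromen-5-yl]methanone | COCOc1cc(OC)cc(OC)c1C(=O)c1cc(O[Si](C(C)C)(C(C)C)C(C)C)cc2OC(C)(C)C=Cc12 | intermediate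
15 | [2,4-dimethoxy-6-(methoxymethoxy)phenyl](7-hydroxy-2,2-dimethyl-2H-chromen-5-yl)methanone | COCOc1cc(OC)cc(OC)c1C(=O)c1cc(O)cc2OC(C)(C)C=Cc12 | intermediate
16 | (2-hydroxy-4,6-dimethoxyphenyl)(7-hydroxy-2,2-dimethyl-2H-chromen-5-yl)methanone | COc1cc(O)c(C(=O)c2cc(O)cc3c2C=CC(C)(C)O3)c(OC)c1 | target

## Step count and least certain steps

Total: 10 steps. Longest linear sequence: 8 steps (steps 1–5, 8, 9, 10); the ring A branch is steps 6–7.

**Step 8 (key step).** The most likely failure is stalling at the aroyl divalent palladium stage, because the aryl group of 12 must be transferred from a carbon flanked by two alkoxy groups. While the cycle waits, protodestannylation of the electron-rich stannane, hydrolysis or reduction of the acylpalladium species and precipitation of palladium can take over. If CO is depleted, direct biaryl coupling can compete. The fallback separates the carbonylation from the crowded C–C bond formation. From 8, palladium-catalysed aminocarbonylation (Pd(OAc)2, Xantphos, CO, N,O-dimethylhydroxylamine hydrochloride, Et3N, toluene, 80 °C) should give the Weinreb amide N-methoxy-N,2,2-trimethyl-7-(triisopropylsilyloxy)-2H-chromene-5-carboxamide F1. The aryllithium 11, made from 10 as in step 7, should add to it at −78 → 0 °C and give 14 on work-up, where the route is rejoined.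

**Step 7.** The most likely failure is incomplete regiocontrol of the deprotonation: some lithiation between the two methoxyls would give an isomeric stannane that is hard to separate. The electron-rich stannane can also lose tin on acidic silica. The fallback fixes the position with a halogen. From 9, ortho-selective bromination (NBS, cat. i-Pr2NH, CH2Cl2, −78 → 0 °C) should give 2-bromo-3,5-dimethoxyphenol F2. At this stage an isomer can be separated and recognised by its symmetry. Methoxymethylation gives 2-bromo-1,5-dimethoxy-3-(methoxymethoxy)benzene F3, and bromine–lithium exchange (n-BuLi, THF, −78 °C) gives 11 and, with Bu3SnCl, 12.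

**Step 4.** The most likely failure is loss or transfer of the triflyl group when the C4 alkoxide forms beside the C5 sulfonate (attack at sulfur through a six-membered arrangement), or partial desilylation by methoxide. The fallback changes the order of events. From 5, reduction of the hydrogen-bonded ketone (NaBH4 in excess, EtOH/THF, rt) should give 2,2-dimethyl-7-(triisopropylsilyloxy)chromane-4,5-diol F4. This ortho-hydroxybenzyl alcohol dehydrates readily with a trace of acid to 2,2-dimethyl-7-(triisopropylsilyloxy)-2H-chromen-5-ol F5. Triflation (Tf2O, pyridine, CH2Cl2, 0 °C) then gives 8, bypassing steps 3–5.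

**Step 10.** The most likely failure is acid-mediated addition of methanol or water across C3=C4, or oligomerisation through the C4 benzylic cation, if the acetal cleavage needs prolonged heating. The fallback reverses the order of the deprotections and cleaves the acetal by chelation, not by protic acid. From 14, MgBr2·OEt2 with butane-1-thiol in Et2O at rt should remove the methoxymethyl group, with magnesium held between the ketone and the acetal oxygens, to give (2-hydroxy-4,6-dimethoxyphenyl)[2,2-dimethyl-7-(triisopropylsilyloxy)-2H-chromen-5-yl]methanone F6. TBAF in THF at 0 °C then gives 16.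

## Further compounds

F1 | step 8 | N-methoxy-N,2,2-trimethyl-7-(triisopropylsilyloxy)-2H-chromene-5-carboxamide | CON(C)C(=O)c1cc(O[Si](C(C)C)(C(C)C)C(C)C)cc2OC(C)(C)C=Cc12
F2 | step 7 | 2-bromo-3,5-dimethoxyphenol | COc1cc(O)c(Br)c(OC)c1
F3 | step 7 | 2-bromo-1,5-dimethoxy-3-(methoxymethoxy)benzene | COCOc1cc(OC)cc(OC)c1Br
F4 | step 4 | 2,2-dimethyl-7-(triisopropylsilyloxy)chromane-4,5-diol (racemate) | CC(C)[Si](Oc1cc(O)c2C(O)CC(C)(C)Oc2c1)(C(C)C)C(C)C
F5 | step 4 | 2,2-dimethyl-7-(triisopropylsilyloxy)-2H-chromen-5-ol | CC1(C)C=Cc2c(O)cc(O[Si](C(C)C)(C(C)C)C(C)C)cc2O1
F6 | step 10 | (2-hydroxy-4,6-dimethoxyphenyl)[2,2-dimethyl-7-(triisopropylsilyloxy)-2H-chromen-5-yl]methanone | COc1cc(O)c(C(=O)c2cc(O[Si](C(C)C)(C(C)C)C(C)C)cc3OC(C)(C)C=Cc23)c(OC)c1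
A1 | alternative 1 | methyl 7-[(tert-butyldimethylsilyl)oxy]-2,2-dimethyl-2H-chromene-5-carboxylate | COC(=O)c1cc(O[Si](C)(C)C(C)(C)C)cc2OC(C)(C)C=Cc12
A2 | alternative 1 | methyl 5-[(tert-butyldimethylsilyl)oxy]-2-formyl-3-hydroxybenzoate | COC(=O)c1cc(O[Si](C)(C)C(C)(C)C)cc(O)c1C=O
A3 | alternative 1 | (2-methylprop-1-en-1-yl)boronic acid | CC(C)=CB(O)O
A4 | alternative 1 | dibenzylamine | C(NCc1ccccc1)c1ccccc1
A5 | alternative 1 | methyl 3,5-dihydroxybenzoate | COC(=O)c1cc(O)cc(O)c1
A6 | alternative 2 | [2-[(E)-3-hydroxy-3-methylbut-1-enyl]-3,5-bis(methoxymethoxy)phenyl][2,4-dimethoxy-6-(methoxymethoxy)phenyl]methanone | COCOc1cc(OC)cc(OC)c1C(=O)c1cc(OCOC)cc(OCOC)c1/C=C/C(C)(C)O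
A7 | alternative 2 | 1-iodo-2,4-bis(methoxymethoxy)benzene | COCOc1ccc(I)c(OCOC)c1
A8 | alternative 2 | 2,4-dimethoxy-6-(methoxymethoxy)benzoic anhydride | COCOc1cc(OC)cc(OC)c1C(=O)OC(=O)c1c(OC)cc(OC)cc1OCOC
A9 | alternative 2 | 2-methylbut-3-en-2-ol | C=CC(C)(C)O
A10 | alternative 2 | norbornene (bicyclo[2.2.1]hept-2-ene) | C1=CC2CCC1C2
A11 | alternative 3 | 5-bromo-7-(methoxymethoxy)-2,2-dimethyl-2H-chromene | COCOc1cc(Br)c2C=CC(C)(C)Oc2c1
A12 | alternative 3 | 2-bromo-4-(methoxymethoxy)-6-(trimethylsilyl)phenyl trifluoromethanesulfonate | COCOc1cc(Br)c(OS(=O)(=O)C(F)(F)F)c([Si](C)(C)C)c1
A13 | alternative 3 | 3-bromo-5-(methoxymethoxy)benzyne | COCOC1=CC#CC(Br)=C1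
A14 | alternative 3 | 3-methylbut-2-enal | CC(C)=CC=O
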